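The pyran ring is cut at C3–C4 and O1–C2. C4 is an unsubstituted methylene on C4a of ring A, ortho to the C8a–O1 oxygen, so ring A can act as an ortho-quinone methide. C3 bears oxygen, so C2, C3 and O3 can arrive together as benzyloxyacetaldehyde. One aminocatalytic operation joins them: it forges C3–C4, fixes (3S) and closes the pyran as a lactol. Its precursor is a 2-(tosylmethyl)phenol with O7 as benzyl and O5 as MOM ether. Ring B then enters at C2 as a Grignard reagent. Acid recloses the ring 2,3-trans and frees only O5 and O4' for galloylation, and hydrogenolysis ends the route.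

Key step: step 5

Assumption: the sense of induction follows the usual shielding model for diarylprolinol silyl ethers (E, s-trans enamine attacked anti to the CPh2(OSiMe3) group). This pairs the (R)-amine, C[Si](C)(C)OC(c1ccccc1)(c1ccccc1)[C@H]1CCCN1, with the (3S) product.
Remark: flavan numbering (O1, C2–C4, C4a, C5–C8, C8a; ring B primed) is used for all intermediates.

Step 1
Reactants: 1 2,4,6-trihydroxybenzaldehyde
Product: 2 4-(benzyloxy)-2,6-dihydroxybenzaldehyde
Conditions: BnBr (1.0 equiv), K2CO3 (1.0 equiv), DMF, 0 °C → rt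
Reagents that add atoms: benzyl bromide, BrCc1ccccc1
Why: Williamson ether synthesis with base and halide as limiting reagents: the 4-OH, para to the formyl group, is the most acidic and least hindered hydroxyl, whereas the 2- and 6-OH flank the carbonyl and share its hydrogen bond, so the future O7 should be benzylated first.

Step 2
Reactants: 2 4-(benzyloxy)-2,6-dihydroxybenzaldehyde
Product: 3 4-(benzyloxy)-2-hydroxy-6-(methoxymethoxy)benzaldehyde
Conditions: MOMCl (1.05 equiv), K2CO3 (1.1 equiv), acetone, 0 °C → rt
Reagents that add atoms: chloromethyl methyl ether, COCCl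
Why: Williamson-type MOM ether formation: 2 is symmetric, so either ortho hydroxyl gives the same mono-ether, and the remaining hydroxyl is then held in a strong hydrogen bond to the formyl oxygen and is too poor a nucleophile for the small excess of MOMCl.

Step 3
Reactants: 3 4-(benzyloxy)-2-hydroxy-6-(methoxymethoxy)benzaldehyde
Product: 4 5-(benzyloxy)-2-(hydroxymethyl)-3-(methoxymethoxy)phenol
Conditions: NaBH4, THF–EtOH, 0 °C; pH 7 buffer quench; used crude
Reagents that add atoms: none
Why: Borohydride reduction of the aldehyde; cold, non-acidic handling keeps the very electron-rich ortho-hydroxybenzyl alcohol from ionising, and it is carried on without storage.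

Step 4
Reactants: 4 5-(benzyloxy)-2-(hydroxymethyl)-3-(methoxymethoxy)phenol
Product: 5 5-(benzyloxy)-3-(methoxymethoxy)-2-(tosylmethyl)phenol
Conditions: p-TolSO2H (1.5 equiv), CH2Cl2, 0 °C → rt
Reagents that add atoms: p-toluenesulfinic acid, Cc1ccc(S(=O)O)cc1
Why: SN1-type substitution of an activated benzylic alcohol by a sulfinic acid: the reagent is acidic enough to ionise the 2,4,6-trioxygenated benzylic position but too weak to cleave the aryl MOM ether in an aprotic solvent, and its soft sulfur should capture the cation faster than ring A alkylates itself, any sulfinate ester reverting to the more stable sulfone.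

Step 5
Reactants: 5 5-(benzyloxy)-3-(methoxymethoxy)-2-(tosylmethyl)phenol; 6 benzyloxyacetaldehyde
Product: 10 (3S)-3,7-bis(benzyloxy)-5-(methoxymethoxy)chroman-2-ol (C2 epimers), via ortho-quinone methide 7 (not isolated), via catalyst enamine 8 (not isolated), via open-chain hydroxy aldehyde 9 (not isolated)
Conditions: (R)-2-[diphenyl(trimethylsilyloxy)methyl]pyrrolidine (20 mol %), 5% aq NaHCO3, toluene, 0 °C → rt; 6 (2 equiv) added in portions
Reagents that add atoms: none
Why: Bicarbonate deprotonates the phenol of 5 and p-toluenesulfinate leaves, releasing ortho-quinone methide 7 at low concentration, while the amine condenses with 6 to the E-enamine 8, whose nucleophilic carbon adds to the exocyclic CH2 of 7 (the future C4) and rearomatises ring A. This is the known secondary-amine-catalysed enantioselective conjugate addition of aldehydes to ortho-quinone methides generated from 2-(sulfonylmethyl)phenols, which delivers chroman-2-ols. Hydrolysis of the iminium ion returns the catalyst and gives 9, whose phenol O1 adds to the aldehyde carbon C2 in a 6-exo-trig hemiacetalisation that closes the pyran ring. C3 is set by the catalyst: the CPh2(OSiMe3) group of the (R)-amine blocks one face of the s-trans E-enamine, so the methide is taken up on the open face, which corresponds to (3S), while C2 is an inconsequential hemiacetal mixture. The step needs conjugate addition to outrun self-aldol of 6 and self-condensation of 7: the donor oxygens at C5 and C7 tame 7, biphasic release keeps it dilute, 6 is fed in portions, and the unsubstituted methide carbon offers no steric barrier. Lactol closure withdraws the α-branched aldehyde from further enamine equilibria and so protects C3 from epimerisation.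

Step 6
Reactants: 11 2-(benzyloxy)phenol
Product: 12 2-(benzyloxy)-4-bromophenol
Conditions: NBS (1.0 equiv), MeCN, −10 → 0 °C
Reagents that add atoms: N-bromosuccinimide, O=C1CCC(=O)N1Br
Why: Electrophilic aromatic bromination: the free hydroxyl is the stronger director and NBS in acetonitrile favours its para position, which puts bromine on the future C1' with the free oxygen as O4' and the benzyl ether as O3'.

Step 7
Reactants: 12 2-(benzyloxy)-4-bromophenol
Product: 13 2-(benzyloxy)-4-bromo-1-(methoxymethoxy)benzene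
Conditions: MOMCl (1.2 equiv), K2CO3 (1.5 equiv), acetone, rt
Reagents that add atoms: chloromethyl methyl ether, COCCl
Why: Williamson-type MOM ether formation gives O4' the same acid-labile mask as O5, so that exactly the two oxygens to be galloylated are released together later, and it removes the acidic proton before magnesium insertion.

Step 8
Reactants: 13 2-(benzyloxy)-4-bromo-1-(methoxymethoxy)benzene; 10 (3S)-3,7-bis(benzyloxy)-5-(methoxymethoxy)chroman-2-ol
Product: 15 (2S)-2-(benzyloxy)-1-[3-(benzyloxy)-4-(methoxymethoxy)phenyl]-3-[4-(benzyloxy)-2-hydroxy-6-(methoxymethoxy)phenyl]propan-1-ol (carbinol epimers), via arylmagnesium bromide 14 (not isolated)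
Conditions: 13 (3 equiv), Mg turnings, I2 (cat.), THF, 45 °C; then 10, THF, −20 °C → rt; aqueous quench
Reagents that add atoms: none
Why: Grignard addition to a lactol: one equivalent of 14 deprotonates 10 and opens it to the magnesium phenoxide of aldehyde 9, a second adds to C2 and forms C2–C1', the new carbinol centre arises as a mixture that does not matter because step 9 erases it, and fast addition at low temperature leaves the α-alkoxy centre C3 unenolised.

Step 9
Reactants: 15 (2S)-2-(benzyloxy)-1-[3-(benzyloxy)-4-(methoxymethoxy)phenyl]-3-[4-(benzyloxy)-2-hydroxy-6-(methoxymethoxy)phenyl]propan-1-ol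
Product: 17 (2R,3S)-3,7-bis(benzyloxy)-2-[3-(benzyloxy)-4-hydroxyphenyl]chroman-5-ol, via bis-MOM trans-chroman 16 (not isolated)
Conditions: HCl (ca. 1 M) in MeOH–THF, 0.01 M in 15, 0 °C → 45 °C
Reagents that add atoms: none
Why: Acid-promoted SN1 cyclodehydration combined with acetal cleavage, the known way from MOM-protected 1,3-diarylpropane-1,2-diol derivatives to 2,3-trans-flavan-3-ols: both carbinol epimers ionise to the same O4'-stabilised benzylic cation, O1 closes through the half-chair that keeps the aryl group and the C3 benzyloxy group pseudo-equatorial so that C2 should form as R relative to the untouched (3S) centre, the solvent then converts both MOM groups into dimethoxymethane and so keeps formaldehyde equivalents away from C6 and C8, and since ring A without its MOM group has two equivalent ortho hydroxyls, the order of events cannot change the constitution of the product.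

Step 10
Reactants: 17 (2R,3S)-3,7-bis(benzyloxy)-2-[3-(benzyloxy)-4-hydroxyphenyl]chroman-5-ol; 18 3,4,5-tris(benzyloxy)benzoic acid
Product: 19 (2R,3S)-3,7-bis(benzyloxy)-2-{3-(benzyloxy)-4-[3,4,5-tris(benzyloxy)benzoyloxy]phenyl}chroman-5-yl 3,4,5-tris(benzyloxy)benzoate
Conditions: 18 (2.4 equiv), DCC (2.6 equiv), DMAP (0.3 equiv), CH2Cl2, 0 °C → rt
Reagents that add atoms: none
Why: Steglich esterification: O5–H and O4'–H are the only free hydroxyls in 17, both are phenols that acylate readily under DMAP catalysis, and no stereocentre is involved.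

Step 11
Reactants: 19 (2R,3S)-3,7-bis(benzyloxy)-2-{3-(benzyloxy)-4-[3,4,5-tris(benzyloxy)benzoyloxy]phenyl}chroman-5-yl 3,4,5-tris(benzyloxy)benzoate
Product: 20 catechin 5,4'-di-O-gallate, (2R,3S)
Conditions: H2 (1 atm), Pd(OH)2/C, THF–EtOAc, 1% AcOH, rt; filtration; reversed-phase chromatography (0.1% HCO2H)
Reagents that add atoms: none
Why: Catalytic hydrogenolysis of all nine benzyl ethers, standard for perbenzylated galloyl flavan-3-ols: the aryl esters and the cyclic C2–O1 bond are known to survive, and the aprotic, slightly acidic medium is chosen to suppress solvolysis of the phenolic esters and an O4' to O3' acyl shift once the catechol hydroxyl is free, so C2 and C3 stay as set.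

Compound list
1 | 2,4,6-trihydroxybenzaldehyde | O=Cc1c(O)cc(O)cc1O | starting material
2 | 4-(benzyloxy)-2,6-dihydroxybenzaldehyde | O=Cc1c(O)cc(OCc2ccccc2)cc1O | intermediate
3 | 4-(benzyloxy)-2-hydroxy-6-(methoxymethoxy)benzaldehyde | COCOc1cc(OCc2ccccc2)cc(O)c1C=O | intermediate
4 | 5-(benzyloxy)-2-(hydroxymethyl)-3-(methoxymethoxy)phenol | COCOc1cc(OCc2ccccc2)cc(O)c1CO | intermediate
5 | 5-(benzyloxy)-3-(methoxymethoxy)-2-(tosylmethyl)phenol | Cc1ccc(S(=O)(=O)Cc2c(O)cc(OCc3ccccc3)cc2OCOC)cc1 | intermediate
6 | benzyloxyacetaldehyde | O=CCOCc1ccccc1 | starting material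
7 | 3-(benzyloxy)-5-(methoxymethoxy)-6-methylidenecyclohexa-2,4-dien-1-one (ring A ortho-quinone methide) | C=C1C(=O)C=C(OCc2ccccc2)C=C1OCOC | intermediate
8 | (R)-1-[(E)-2-(benzyloxy)ethenyl]-2-[diphenyl(trimethylsilyloxy)methyl]pyrrolidine (catalyst enamine) | C[Si](C)(C)OC(c1ccccc1)(c1ccccc1)[C@H]1CCCN1/C=C/OCc1ccccc1 | intermediate
9 | (S)-2-(benzyloxy)-3-[4-(benzyloxy)-2-hydroxy-6-(methoxymethoxy)phenyl]propanal | O=C[C@@H](OCc1ccccc1)Cc1c(O)cc(OCc2ccccc2)cc1OCOC | intermediate
10 | (3S)-3,7-bis(benzyloxy)-5-(methoxymethoxy)chroman-2-ol, C2 epimers | COCOc1cc(OCc2ccccc2)cc2OC(O)[C@@H](OCc3ccccc3)Cc12 | intermediate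
11 | 2-(benzyloxy)phenol | Oc1ccccc1OCc1ccccc1 | starting material
12 | 2-(benzyloxy)-4-bromophenol | Oc1ccc(Br)cc1OCc1ccccc1 | intermediate
13 | 2-(benzyloxy)-4-bromo-1-(methoxymethoxy)benzene | COCOc1ccc(Br)cc1OCc1ccccc1 | intermediate
14 | [3-(benzyloxy)-4-(methoxymethoxy)phenyl]magnesium bromide | COCOc1ccc([Mg]Br)cc1OCc1ccccc1 | intermediate
15 | (2S)-2-(benzyloxy)-1-[3-(benzyloxy)-4-(methoxymethoxy)phenyl]-3-[4-(benzyloxy)-2-hydroxy-6-(methoxymethoxy)phenyl]propan-1-ol, carbinol epimers | COCOc1ccc(C(O)[C@@H](OCc2ccccc2)Cc2c(O)cc(OCc3ccccc3)cc2OCOC)cc1OCc1ccccc1 | intermediate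
16 | (2R,3S)-3,7-bis(benzyloxy)-2-[3-(benzyloxy)-4-(methoxymethoxy)phenyl]-5-(methoxymethoxy)chroman | COCOc1ccc([C@H]2Oc3cc(OCc4ccccc4)cc(OCOC)c3C[C@@H]2OCc2ccccc2)cc1OCc1ccccc1 | intermediate
17 | (2R,3S)-3,7-bis(benzyloxy)-2-[3-(benzyloxy)-4-hydroxyphenyl]chroman-5-ol | Oc1ccc([C@H]2Oc3cc(OCc4ccccc4)cc(O)c3C[C@@H]2OCc2ccccc2)cc1OCc1ccccc1 | intermediate
18 | 3,4,5-tris(benzyloxy)benzoic acid | OC(=O)c1cc(OCc2ccccc2)c(OCc2ccccc2)c(OCc2ccccc2)c1 | starting material
19 | (2R,3S)-3,7-bis(benzyloxy)-2-{3-(benzyloxy)-4-[3,4,5-tris(benzyloxy)benzoyloxy]phenyl}chroman-5-yl 3,4,5-tris(benzyloxy)benzoate | O=C(Oc1ccc([C@H]2Oc3cc(OCc4ccccc4)cc(OC(=O)c4cc(OCc5ccccc5)c(OCc5ccccc5)c(OCc5ccccc5)c4)c3C[C@@H]2OCc2ccccc2)cc1OCc1ccccc1)c1cc(OCc2ccccc2)c(OCc2ccccc2)c(OCc2ccccc2)c1 | intermediate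
20 | catechin 5,4'-di-O-gallate, (2R,3S) | O=C(Oc1ccc([C@H]2Oc3cc(O)cc(OC(=O)c4cc(O)c(O)c(O)c4)c3C[C@@H]2O)cc1O)c1cc(O)c(O)c(O)c1 | target

Total steps: 11. Longest linear sequence: 9 (steps 1–5 and 8–11). Steps 6 and 7 form the ring B branch.

Steps most likely to fail

Step 5. Three processes could erode conversion or enantiopurity: self-aldol of the α-oxy aldehyde, interception of the methide by water or by the amine, and weak facial discrimination. The fallback sets out from 3 and comes back at 17. It sets C3 by asymmetric hydrogenation instead of enamine addition.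
- The chelated phenol of 3 is capped (NaH, MOMCl, DMF) to give 4-(benzyloxy)-2,6-bis(methoxymethoxy)benzaldehyde F1.
- Horner–Wadsworth–Emmons olefination with ethyl 2-(benzyloxy)-2-(diethoxyphosphoryl)acetate (NaH, THF) should give ethyl (Z)-2-(benzyloxy)-3-[4-(benzyloxy)-2,6-bis(methoxymethoxy)phenyl]prop-2-enoate F2.
- LiOH then gives (Z)-2-(benzyloxy)-3-[4-(benzyloxy)-2,6-bis(methoxymethoxy)phenyl]prop-2-enoic acid F3.
- Homogeneous hydrogenation of this α-alkoxycinnamic acid with Ru(OAc)2(binap), using the ligand antipode that delivers the S acid, should give (S)-2-(benzyloxy)-3-[4-(benzyloxy)-2,6-bis(methoxymethoxy)phenyl]propanoic acid F4. The benzyl ethers are not touched.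
- BH3·THF reduces it to (S)-2-(benzyloxy)-3-[4-(benzyloxy)-2,6-bis(methoxymethoxy)phenyl]propan-1-ol F5.
- Dess–Martin oxidation gives (S)-2-(benzyloxy)-3-[4-(benzyloxy)-2,6-bis(methoxymethoxy)phenyl]propanal F6.
- A slight excess of 14 adds to give (2S)-2-(benzyloxy)-1-[3-(benzyloxy)-4-(methoxymethoxy)phenyl]-3-[4-(benzyloxy)-2,6-bis(methoxymethoxy)phenyl]propan-1-ol F7.
- Under the conditions of step 9 all three MOM groups fall, ring A becomes symmetric, and closure through either ortho hydroxyl gives 17.

Step 9. The cationic closure could show an insufficient trans preference. It could also lose material through intermolecular Friedel–Crafts capture of the cation at C6 or C8 of ring A, or suffer attack of formaldehyde equivalents on ring A. The fallback sets out from 15 and comes back at 16, then 17. The ring is closed by invertive displacement, and MOM removal becomes a separate operation.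
- Step 8 is run with added MgBr2·OEt2 at low temperature, so that chelation between the aldehyde oxygen and O3 favours the syn adduct.
- This isomer, (1S,2S)-2-(benzyloxy)-1-[3-(benzyloxy)-4-(methoxymethoxy)phenyl]-3-[4-(benzyloxy)-2-hydroxy-6-(methoxymethoxy)phenyl]propan-1-ol F8, is separated by chromatography.
- It is closed by intramolecular Mitsunobu etherification (PPh3, DIAD, THF, 0 °C). O1 displaces the activated benzylic oxygen with inversion to give 16, this time isolated.
- Catalytic HCl in MeOH then removes the MOM ethers to give 17.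

Step 4. Self-alkylation of ring A by its own benzylic cation (oligomerisation) or loss of the MOM ether could compete with capture by sulfur. The fallback sets out from 3 and comes back at 5, and it avoids the free benzylic alcohol altogether.
- Reductive amination of 3 (Me2NH, NaBH(OAc)3, 1,2-dichloroethane) should give the hydrogen-bond-stabilised Mannich base 5-(benzyloxy)-2-[(dimethylamino)methyl]-3-(methoxymethoxy)phenol F9.
- MeI in MeCN quaternises it to [4-(benzyloxy)-2-hydroxy-6-(methoxymethoxy)benzyl]trimethylammonium iodide F10.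
- Warming with p-TolSO2Na in aqueous MeCN expels trimethylamine and adds sulfinate by elimination–addition, the established substitution of phenolic Mannich salts, to give 5.

Further compounds
F1 | step 5 | 4-(benzyloxy)-2,6-bis(methoxymethoxy)benzaldehyde | COCOc1cc(OCc2ccccc2)cc(OCOC)c1C=O
F2 | step 5 | ethyl (Z)-2-(benzyloxy)-3-[4-(benzyloxy)-2,6-bis(methoxymethoxy)phenyl]prop-2-enoate | CCOC(=O)/C(OCc1ccccc1)=C/c1c(OCOC)cc(OCc2ccccc2)cc1OCOC
F3 | step 5 | (Z)-2-(benzyloxy)-3-[4-(benzyloxy)-2,6-bis(methoxymethoxy)phenyl]prop-2-enoic acid | OC(=O)/C(OCc1ccccc1)=C/c1c(OCOC)cc(OCc2ccccc2)cc1OCOC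
F4 | step 5 | (S)-2-(benzyloxy)-3-[4-(benzyloxy)-2,6-bis(methoxymethoxy)phenyl]propanoic acid | OC(=O)[C@@H](OCc1ccccc1)Cc1c(OCOC)cc(OCc2ccccc2)cc1OCOC
F5 | step 5 | (S)-2-(benzyloxy)-3-[4-(benzyloxy)-2,6-bis(methoxymethoxy)phenyl]propan-1-ol | OC[C@@H](OCc1ccccc1)Cc1c(OCOC)cc(OCc2ccccc2)cc1OCOC
F6 | step 5 | (S)-2-(benzyloxy)-3-[4-(benzyloxy)-2,6-bis(methoxymethoxy)phenyl]propanal | O=C[C@@H](OCc1ccccc1)Cc1c(OCOC)cc(OCc2ccccc2)cc1OCOC
F7 | step 5 | (2S)-2-(benzyloxy)-1-[3-(benzyloxy)-4-(methoxymethoxy)phenyl]-3-[4-(benzyloxy)-2,6-bis(methoxymethoxy)phenyl]propan-1-ol, carbinol epimers | COCOc1ccc(C(O)[C@@H](OCc2ccccc2)Cc2c(OCOC)cc(OCc3ccccc3)cc2OCOC)cc1OCc1ccccc1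
F8 | step 9 | (1S,2S)-2-(benzyloxy)-1-[3-(benzyloxy)-4-(methoxymethoxy)phenyl]-3-[4-(benzyloxy)-2-hydroxy-6-(methoxymethoxy)phenyl]propan-1-ol | COCOc1ccc([C@H](O)[C@@H](OCc2ccccc2)Cc2c(O)cc(OCc3ccccc3)cc2OCOC)cc1OCc1ccccc1
F9 | step 4 | 5-(benzyloxy)-2-[(dimethylamino)methyl]-3-(methoxymethoxy)phenol | CN(C)Cc1c(O)cc(OCc2ccccc2)cc1OCOC
F10 | step 4 | [4-(benzyloxy)-2-hydroxy-6-(methoxymethoxy)benzyl]trimethylammonium iodide | C[N+](C)(C)Cc1c(O)cc(OCc2ccccc2)cc1OCOC.[I-]
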